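**Retrosynthetic overview**
1. The plan rests on the benzene ring C1′–C6′: chain on C1′, oxygens on C2′, C4′ and C5′ (O2′/O5′ para, chain ortho to O2′, O4′ ortho to O5′), CHO on C3′, H on C6′. This is the pattern that an alkoxy(1-alkoxyvinyl)carbene chromium complex, CO and a terminal alkyne give in one benzannulation.
2. Endgame: C3′–CHO by magnesium-mediated ortho-formylation at the only free position ortho to O2′–H, then ester saponification and acid hydrolysis of the two MOM ethers on O4′ and O5′.
3. Ring formation (the only ring, step 14): bonds C5′–C6′, C1′–C2′ and C2′–C3′ from carbene complex 20 (C5′, C4′, C3′), one CO ligand (C2′) and alkyne 12 (C1′, C6′).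
4. Alkyne 12: C12–C13 by copper-mediated coupling of allylic bromide 9 with TMS-acetylene; C2 (S) by Ru-catalysed asymmetric hydrogenation of the tiglic-type acid 5, made by ω-oxidation of farnesyl acetate.
5. Carbene 20: Fischer synthesis from lithiated methoxymethyl vinyl ether, Cr(CO)6 and MOMCl.

Key step: step 14

Remark 1: The two carbene-derived oxygens are carried as methoxymethyl ethers. An aryl methyl ether para to a phenoxide and ortho to a second aryloxide resists thiolate cleavage, and boron or aluminium halides would close the free C2′ hydroxyl onto the C10=C11 alkene; MOM ethers leave in dilute aqueous acid.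
Remark 2: The alkyne partner has a fourteen-carbon main chain (tetradeca-6,10-dien-13-ynoate); C13 becomes ring carbon C1′ and C12 the benzylic CH2.
Remark 3: The ethynyl unit is introduced as TMS-acetylene under CuI/carbonate, because an ethynyl Grignard reagent would endanger the methyl ester and the C2 stereocentre.
Remark 4: Methoxymethyl vinyl ether is assumed not to be a catalogue chemical and is made in two steps. SMILES has no hapto bond, so complex 21 is written as the arene and the Cr(CO)3 fragment joined by a dot.

**Route**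

Step 1
Reactants: 1 (2E,6E)-farnesol
Product: 2 (2E,6E)-farnesyl acetate
Conditions: Ac2O, pyridine, DMAP (cat.), CH2Cl2, 0 °C → rt
Reagents that add atoms: acetic anhydride, CC(=O)OC(C)=O
Why: DMAP-catalysed acetylation of the primary allylic alcohol masks the C1 oxygen and deactivates the 2,3-alkene toward the allylic oxidation that follows.

Step 2
Reactants: 2 (2E,6E)-farnesyl acetate
Product: 3 (2E,6E,10E)-12-hydroxy-3,7,11-trimethyldodeca-2,6,10-trien-1-yl acetate
Conditions: SeO2 (cat.), t-BuOOH, salicylic acid (cat.), CH2Cl2, rt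
Reagents that add atoms: tert-butyl hydroperoxide, CC(C)(C)OO; selenium dioxide, O=[Se]=O
Why: SeO2/t-BuOOH allylic oxidation (Riley type, ene reaction then [2,3]-shift) should attack the most electron-rich, terminal trisubstituted alkene at its (E)-methyl group and give the (E)-allylic alcohol, and any aldehyde 4 formed by over-oxidation is carried into step 3 together with 3.

Step 3
Reactants: 3 (2E,6E,10E)-12-hydroxy-3,7,11-trimethyldodeca-2,6,10-trien-1-yl acetate
Product: 4 (2E,6E,10E)-3,7,11-trimethyl-12-oxododeca-2,6,10-trien-1-yl acetate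
Conditions: MnO2 (activated, excess), CH2Cl2, rt
Reagents that add atoms: none
Why: Activated MnO2 oxidises only the allylic alcohol to the (E)-enal and leaves the acetate and the other alkenes untouched.

Step 4
Reactants: 4 (2E,6E,10E)-3,7,11-trimethyl-12-oxododeca-2,6,10-trien-1-yl acetate
Product: 5 (2E,6E,10E)-12-acetoxy-2,6,10-trimethyldodeca-2,6,10-trienoic acid
Conditions: NaClO2, NaH2PO4, 2-methyl-2-butene, t-BuOH/H2O, 0 °C → rt
Reagents that add atoms: sodium chlorite, [Na+].[O-]Cl=O
Why: Pinnick oxidation converts the enal into the tiglic-type (E)-acid without isomerisation, with 2-methyl-2-butene trapping hypochlorous acid so that the chain alkenes are spared.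

Step 5
Reactants: 5 (2E,6E,10E)-12-acetoxy-2,6,10-trimethyldodeca-2,6,10-trienoic acid
Product: 6 (2S,6E,10E)-12-acetoxy-2,6,10-trimethyldodeca-6,10-dienoic acid
Conditions: H2 (4 atm), Ru(OAc)2[(S)-H8-BINAP] (1 mol %), MeOH, rt
Reagents that add atoms: none
Why: In this Noyori-type asymmetric hydrogenation the carboxylate binds ruthenium so that only the conjugated C2=C3 alkene is reduced, and the (S)-ligand, the sense that converts (E)-2-methylalk-2-enoic acids into (S)-2-methylalkanoic acids, should set C2 as S, while the isolated trisubstituted alkenes and the allylic acetate are not substrates of this catalyst.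

Step 6
Reactants: 6 (2S,6E,10E)-12-acetoxy-2,6,10-trimethyldodeca-6,10-dienoic acid
Product: 8 methyl (2S,6E,10E)-12-hydroxy-2,6,10-trimethyldodeca-6,10-dienoate, via potassium hydroxy carboxylate 7 (not isolated)
Conditions: K2CO3, MeOH, rt; evaporate; MeI, DMF, rt
Reagents that add atoms: iodomethane, CI
Why: Zemplén-type methanolysis frees the allylic alcohol while the acid rests as its carboxylate (no enolisation at C2), and the carboxylate is then the only nucleophile that iodomethane alkylates under carbonate in DMF (SN2 esterification).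

Step 7
Reactants: 8 methyl (2S,6E,10E)-12-hydroxy-2,6,10-trimethyldodeca-6,10-dienoate
Product: 9 methyl (2S,6E,10E)-12-bromo-2,6,10-trimethyldodeca-6,10-dienoate
Conditions: PBr3 (0.4 equiv), Et2O, 0 °C; used crude
Reagents that add atoms: phosphorus tribromide, BrP(Br)Br
Why: PBr3 converts the primary allylic alcohol into the bromide through a phosphite ester and SN2 displacement at low temperature without allylic transposition (the farnesol-to-farnesyl bromide reaction), and the methyl ester is inert.

Step 8
Reactants: 9 methyl (2S,6E,10E)-12-bromo-2,6,10-trimethyldodeca-6,10-dienoate; 10 ethynyltrimethylsilane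
Product: 11 methyl (2S,6E,10E)-2,6,10-trimethyl-14-(trimethylsilyl)tetradeca-6,10-dien-13-ynoate
Conditions: CuI, NaI, K2CO3, DMF, rt, degassed
Reagents that add atoms: none
Why: The copper(I) acetylide formed under carbonate should substitute the primary allylic bromide (copper-mediated alkyne–allyl halide coupling, iodide exchange assisting) at the α-carbon with retention of the E-alkene, since SN2′ attack would build a quaternary centre, and the weak base leaves the ester and C2 untouched.

Step 9
Reactants: 11 methyl (2S,6E,10E)-2,6,10-trimethyl-14-(trimethylsilyl)tetradeca-6,10-dien-13-ynoate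
Product: 12 methyl (2S,6E,10E)-2,6,10-trimethyltetradeca-6,10-dien-13-ynoate
Conditions: K2CO3 (cat.), MeOH, 0 °C, short reaction time
Reagents that add atoms: none
Why: Methoxide-catalysed protodesilylation of the alkynylsilane is fast at 0 °C, which keeps the skipped enyne from isomerising to an allene, and methanolysis of the methyl ester is degenerate.

Step 10
Reactants: 13 2-chloroethanol
Product: 14 1-chloro-2-(methoxymethoxy)ethane
Conditions: MOMCl, i-Pr2NEt, CH2Cl2, 0 °C → rt
Reagents that add atoms: chloromethyl methyl ether, COCCl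
Why: Standard MOM ether formation by alkylation of the alcohol with the oxocarbenium-like chloromethyl ether under Hünig's base.

Step 11
Reactants: 14 1-chloro-2-(methoxymethoxy)ethane
Product: 15 methoxymethyl vinyl ether
Conditions: KOt-Bu, DMSO, rt → 50 °C, product distilled out; redistilled from Na
Reagents that add atoms: none
Why: E2 dehydrochlorination of a 2-chloroethyl ether with a hindered alkoxide is the classical vinyl ether synthesis, and the volatile product is removed by distillation as it forms.

Step 12
Reactants: 15 methoxymethyl vinyl ether; 16 chromium hexacarbonyl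
Product: 19 tetramethylammonium pentacarbonyl[2-(methoxymethoxy)acryloyl]chromate, via 1-(methoxymethoxy)vinyllithium 17 (not isolated), via lithium acyl chromate 18 (not isolated)
Conditions: s-BuLi, THF, −78 °C; Cr(CO)6, −78 °C → rt; Me4NBr, H2O (degassed)
Reagents that add atoms: tetramethylammonium bromide, C[N+](C)(C)C.[Br-]
Why: First half of the Fischer carbene synthesis, in which the vinylic C–H next to oxygen is lithiated (lithium held by the acetal oxygens), the vinyllithium adds to a CO ligand of Cr(CO)6 to give the acyl chromate, and cation exchange gives the loosely ion-paired tetramethylammonium salt that can be purified and O-alkylated.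

Step 13
Reactants: 19 tetramethylammonium pentacarbonyl[2-(methoxymethoxy)acryloyl]chromate
Product: 20 pentacarbonyl[(methoxymethoxy)(1-(methoxymethoxy)vinyl)carbene]chromium
Conditions: MOMCl, CH2Cl2, −20 → 0 °C; rapid filtration through SiO2, stored cold under Ar
Reagents that add atoms: chloromethyl methyl ether, COCCl
Why: O-Alkylation of the acyl chromate oxygen by a hard, oxocarbenium-like electrophile (the second half of the Fischer carbene synthesis, as with oxonium salts, alkyl triflates or acyl halides) should give the alkoxycarbene complex.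

Step 14
Reactants: 12 methyl (2S,6E,10E)-2,6,10-trimethyltetradeca-6,10-dien-13-ynoate; 20 pentacarbonyl[(methoxymethoxy)(1-(methoxymethoxy)vinyl)carbene]chromium
Product: 22 methyl (2S,6E,10E)-12-[2-hydroxy-4,5-bis(methoxymethoxy)phenyl]-2,6,10-trimethyldodeca-6,10-dienoate, via tricarbonylchromium arene complex 21 (not isolated)
Conditions: 20 (1.3 equiv), THF (0.05 M), 50 °C, Ar; then MeCN, air, rt
Reagents that add atoms: none
Why: Thermal loss of one CO from 20 lets the alkyne insert into the Cr=C bond to give a vinylcarbene, CO insertion gives a dienylketene, 6π-electrocyclisation joins the ketene carbon to the CH2 terminus of the alkoxyvinyl group, and enolisation gives the phenol as its Cr(CO)3 complex 21, which air releases as 22. This is the Dötz benzannulation of an alkenyl(alkoxy)carbene chromium complex with a terminal alkyne, the closest well-studied relatives of 20 being the 2-dihydropyranyl and isopropenyl complexes. The single ring is closed in a formal [3+2+1] union (three carbene-ligand carbons, two alkyne carbons, one CO) that makes C5′–C6′, C1′–C2′ and C2′–C3′, the last bond by the electrocyclisation. No stereocentre is created, and C2 and both E-alkenes are remote spectators. The step needs regioselective insertion, and the terminal alkyne secures it: its substituted carbon ends next to the CO-derived carbon for steric reasons, so the chain comes out ortho to the new phenol and the hydrogen next to C5′. Chemoselectivity rests on the skipped enyne, whose trisubstituted alkenes do not compete with the alkyne and whose nearest alkene is too close to be trapped by the vinylcarbene, and THF at moderate temperature favours the phenol over cyclobutenone, furan and two-alkyne channels.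

Step 15
Reactants: 22 methyl (2S,6E,10E)-12-[2-hydroxy-4,5-bis(methoxymethoxy)phenyl]-2,6,10-trimethyldodeca-6,10-dienoate
Product: 23 methyl (2S,6E,10E)-12-[3-formyl-2-hydroxy-4,5-bis(methoxymethoxy)phenyl]-2,6,10-trimethyldodeca-6,10-dienoate
Conditions: MgCl2 (anhydrous), Et3N, (CH2O)n, MeCN, reflux, Ar
Reagents that add atoms: paraformaldehyde (as formaldehyde), C=O
Why: In this magnesium-mediated ortho-formylation (Casnati–Skattebøl) the magnesium phenoxide delivers formaldehyde to the ortho carbon through a six-membered transition state and a second formaldehyde oxidises the benzylic alkoxide by hydride transfer, so the aldehyde can only enter at C3′, the one free ortho position, while MOM ethers, ester and alkenes tolerate the weakly basic medium.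

Step 16
Reactants: 23 methyl (2S,6E,10E)-12-[3-formyl-2-hydroxy-4,5-bis(methoxymethoxy)phenyl]-2,6,10-trimethyldodeca-6,10-dienoate
Product: 24 (2S,6E,10E)-12-[3-formyl-2-hydroxy-4,5-bis(methoxymethoxy)phenyl]-2,6,10-trimethyldodeca-6,10-dienoic acid
Conditions: LiOH, THF/MeOH/H2O, rt, degassed; then cold dilute HCl to pH 4
Reagents that add atoms: lithium hydroxide, [Li+].[OH-]
Why: Saponification of the methyl ester at room temperature, with the non-enolisable aldehyde deactivated as its ortho-phenoxide and C2 protected once the carboxylate forms, is placed before the hydroquinone is unmasked so that no free polyphenol meets base.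

Step 17
Reactants: 24 (2S,6E,10E)-12-[3-formyl-2-hydroxy-4,5-bis(methoxymethoxy)phenyl]-2,6,10-trimethyldodeca-6,10-dienoic acid
Product: 25 (2S,6E,10E)-12-(3-formyl-2,4,5-trihydroxyphenyl)-2,6,10-trimethyldodeca-6,10-dienoic acid (CNP0180353.1)
Conditions: 2 M aq. HCl/THF (1:3), 40 °C, degassed, Ar
Reagents that add atoms: none
Why: Specific-acid hydrolysis of the two phenolic MOM acetals through oxocarbenium ions proceeds in dilute aqueous acid at a temperature below that needed for chroman formation or alkene hydration, and oxygen is excluded because the liberated hydroxyhydroquinone is air-sensitive.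

**Compound list**
1 | (2E,6E)-farnesol | CC(C)=CCC/C(C)=C/CC/C(C)=C/CO | starting material
2 | (2E,6E)-farnesyl acetate | CC(=O)OC/C=C(\C)CC/C=C(\C)CCC=C(C)C | intermediate
3 | (2E,6E,10E)-12-hydroxy-3,7,11-trimethyldodeca-2,6,10-trien-1-yl acetate | CC(=O)OC/C=C(\C)CC/C=C(\C)CC/C=C(\C)CO | intermediate
4 | (2E,6E,10E)-3,7,11-trimethyl-12-oxododeca-2,6,10-trien-1-yl acetate | CC(=O)OC/C=C(\C)CC/C=C(\C)CC/C=C(\C)C=O | intermediate
5 | (2E,6E,10E)-12-acetoxy-2,6,10-trimethyldodeca-2,6,10-trienoic acid | CC(=O)OC/C=C(\C)CC/C=C(\C)CC/C=C(\C)C(=O)O | intermediate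
6 | (2S,6E,10E)-12-acetoxy-2,6,10-trimethyldodeca-6,10-dienoic acid | CC(=O)OC/C=C(\C)CC/C=C(\C)CCC[C@H](C)C(=O)O | intermediate
7 | potassium (2S,6E,10E)-12-hydroxy-2,6,10-trimethyldodeca-6,10-dienoate | OC/C=C(\C)CC/C=C(\C)CCC[C@H](C)C(=O)[O-].[K+] | intermediate (not isolated)
8 | methyl (2S,6E,10E)-12-hydroxy-2,6,10-trimethyldodeca-6,10-dienoate | OC/C=C(\C)CC/C=C(\C)CCC[C@H](C)C(=O)OC | intermediate
9 | methyl (2S,6E,10E)-12-bromo-2,6,10-trimethyldodeca-6,10-dienoate | BrC/C=C(\C)CC/C=C(\C)CCC[C@H](C)C(=O)OC | intermediate
10 | ethynyltrimethylsilane | C#C[Si](C)(C)C | starting material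
11 | methyl (2S,6E,10E)-2,6,10-trimethyl-14-(trimethylsilyl)tetradeca-6,10-dien-13-ynoate | C[Si](C)(C)C#CC/C=C(\C)CC/C=C(\C)CCC[C@H](C)C(=O)OC | intermediate
12 | methyl (2S,6E,10E)-2,6,10-trimethyltetradeca-6,10-dien-13-ynoate | C#CC/C=C(\C)CC/C=C(\C)CCC[C@H](C)C(=O)OC | intermediate (key-step precursor)
13 | 2-chloroethanol | OCCCl | starting material
14 | 1-chloro-2-(methoxymethoxy)ethane | COCOCCCl | intermediate
15 | methoxymethyl vinyl ether | C=COCOC | intermediate
16 | chromium hexacarbonyl | O=C=[Cr](=C=O)(=C=O)(=C=O)(=C=O)=C=O | starting material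
17 | 1-(methoxymethoxy)vinyllithium | [Li]C(=C)OCOC | intermediate (not isolated)
18 | lithium pentacarbonyl[2-(methoxymethoxy)acryloyl]chromate | [Li+].C=C(OCOC)C([O-])=[Cr](=C=O)(=C=O)(=C=O)(=C=O)=C=O | intermediate (not isolated)
19 | tetramethylammonium pentacarbonyl[2-(methoxymethoxy)acryloyl]chromate | C[N+](C)(C)C.C=C(OCOC)C([O-])=[Cr](=C=O)(=C=O)(=C=O)(=C=O)=C=O | intermediate
20 | pentacarbonyl[(methoxymethoxy)(1-(methoxymethoxy)vinyl)carbene]chromium | COCOC(=[Cr](=C=O)(=C=O)(=C=O)(=C=O)=C=O)C(=C)OCOC | intermediate (key-step precursor)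
21 | tricarbonyl(η6-arene)chromium complex of 22 | COCOc1cc(C/C=C(\C)CC/C=C(\C)CCC[C@H](C)C(=O)OC)c(O)cc1OCOC.O=C=[Cr](=C=O)=C=O | intermediate (not isolated)
22 | methyl (2S,6E,10E)-12-[2-hydroxy-4,5-bis(methoxymethoxy)phenyl]-2,6,10-trimethyldodeca-6,10-dienoate | COCOc1cc(C/C=C(\C)CC/C=C(\C)CCC[C@H](C)C(=O)OC)c(O)cc1OCOC | intermediate (key-step product)
23 | methyl (2S,6E,10E)-12-[3-formyl-2-hydroxy-4,5-bis(methoxymethoxy)phenyl]-2,6,10-trimethyldodeca-6,10-dienoate | COCOc1cc(C/C=C(\C)CC/C=C(\C)CCC[C@H](C)C(=O)OC)c(O)c(C=O)c1OCOC | intermediate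
24 | (2S,6E,10E)-12-[3-formyl-2-hydroxy-4,5-bis(methoxymethoxy)phenyl]-2,6,10-trimethyldodeca-6,10-dienoic acid | COCOc1cc(C/C=C(\C)CC/C=C(\C)CCC[C@H](C)C(=O)O)c(O)c(C=O)c1OCOC | intermediate
25 | (2S,6E,10E)-12-(3-formyl-2,4,5-trihydroxyphenyl)-2,6,10-trimethyldodeca-6,10-dienoic acid | C/C(=C\Cc1cc(O)c(O)c(C=O)c1O)CC/C=C(\C)CCC[C@H](C)C(=O)O | target

**Step count and risks**
Total step count: 17. Longest linear sequence: 13 steps (steps 1–9, then 14–17); the carbene branch (steps 10–13) has 4 steps.

Most likely to fail, step 14 (benzannulation). The 1-alkoxyvinyl carbene may decompose or oligomerise before CO loss. The vinylcarbene or vinylketene may divert to cyclobutenone, furan or two-alkyne products. The skipped enyne may isomerise, and the electron-rich phenol may be oxidised to the quinone during decomplexation. Fallback, setting out from allylic bromide 9 and returning at target 25: the arene is made first and joined to the chain by allyl–aryl cross-coupling. Commercial benzene-1,2,4-triol is protected (MOMCl, i-Pr2NEt) to 1,2,4-tris(methoxymethoxy)benzene F1. Lithiation between the two meta-related OMOM groups (n-BuLi, THF, 0 °C) and DMF give 2,3,6-tris(methoxymethoxy)benzaldehyde F2. NBS should brominate the position para to one OMOM and ortho to another, giving 5-bromo-2,3,6-tris(methoxymethoxy)benzaldehyde F3. Miyaura borylation (B2pin2, PdCl2(dppf), KOAc, dioxane) gives 2,3,6-tris(methoxymethoxy)-5-(4,4,5,5-tetramethyl-1,3,2-dioxaborolan-2-yl)benzaldehyde F4. Suzuki–Miyaura coupling of F4 with 9 (Pd(PPh3)4, K2CO3, THF/H2O) should give methyl (2S,6E,10E)-12-[3-formyl-2,4,5-tris(methoxymethoxy)phenyl]-2,6,10-trimethyldodeca-6,10-dienoate F5 as the linear E isomer. LiOH gives (2S,6E,10E)-12-[3-formyl-2,4,5-tris(methoxymethoxy)phenyl]-2,6,10-trimethyldodeca-6,10-dienoic acid F6, and the conditions of step 17 remove the three MOM groups to give 25.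

Second, step 17 (unmasking). The free C2′ hydroxyl may add under acid to the C10=C11 alkene (chroman formation), the alkenes may be hydrated, released formaldehyde may attack the electron-rich ring, and the hydroxyhydroquinone may be oxidised by air. Fallback, setting out from 24 and returning at 25: the ring is unmasked at the quinone oxidation level, where no free phenol can add to the chain. PhI(OAc)2 in aqueous MeCN at 0 °C should oxidise the para-(methoxymethoxy)phenol of 24, with loss of the para MOM group, to (2S,6E,10E)-12-[5-formyl-4-(methoxymethoxy)-3,6-dioxocyclohexa-1,4-dien-1-yl]-2,6,10-trimethyldodeca-6,10-dienoic acid F7. Its vinylogous MOM ester is hydrolysed by addition–elimination in aqueous NaHCO3 to (2S,6E,10E)-12-(5-formyl-4-hydroxy-3,6-dioxocyclohexa-1,4-dien-1-yl)-2,6,10-trimethyldodeca-6,10-dienoic acid F8, and Na2S2O4 reduces F8 to 25.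

Third, step 13 (O-alkylation to the carbene). Alkylation of the acyl chromate may be sluggish or go at carbon, and the acetal-type alkoxy group may be lost by hydrolysis on work-up or on silica. Fallback, setting out from 19 and returning at 25: the carbene oxygen is methylated instead and that methyl is later removed oxidatively. MeOTf in CH2Cl2 converts 19 into pentacarbonyl[methoxy(1-(methoxymethoxy)vinyl)carbene]chromium F9. Benzannulation with 12 and air decomplexation as in step 14 give methyl (2S,6E,10E)-12-[2-hydroxy-5-methoxy-4-(methoxymethoxy)phenyl]-2,6,10-trimethyldodeca-6,10-dienoate F10. Formylation as in step 15 gives methyl (2S,6E,10E)-12-[3-formyl-2-hydroxy-5-methoxy-4-(methoxymethoxy)phenyl]-2,6,10-trimethyldodeca-6,10-dienoate F11. LiOH gives (2S,6E,10E)-12-[3-formyl-2-hydroxy-5-methoxy-4-(methoxymethoxy)phenyl]-2,6,10-trimethyldodeca-6,10-dienoic acid F12. PhI(OAc)2 in aqueous MeCN oxidises the para-methoxyphenol of F12, with loss of the methoxy group, to the quinone F7, which is taken on through F8 to 25 as above.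

**Further compounds**
F1 | step 14 | 1,2,4-tris(methoxymethoxy)benzene | COCOc1ccc(OCOC)c(OCOC)c1
F2 | step 14 | 2,3,6-tris(methoxymethoxy)benzaldehyde | COCOc1ccc(OCOC)c(C=O)c1OCOC
F3 | step 14 | 5-bromo-2,3,6-tris(methoxymethoxy)benzaldehyde | COCOc1cc(Br)c(OCOC)c(C=O)c1OCOC
F4 | step 14 | 2,3,6-tris(methoxymethoxy)-5-(4,4,5,5-tetramethyl-1,3,2-dioxaborolan-2-yl)benzaldehyde | COCOc1cc(B2OC(C)(C)C(C)(C)O2)c(OCOC)c(C=O)c1OCOC
F5 | step 14 | methyl (2S,6E,10E)-12-[3-formyl-2,4,5-tris(methoxymethoxy)phenyl]-2,6,10-trimethyldodeca-6,10-dienoate | COCOc1cc(C/C=C(\C)CC/C=C(\C)CCC[C@H](C)C(=O)OC)c(OCOC)c(C=O)c1OCOC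
F6 | step 14 | (2S,6E,10E)-12-[3-formyl-2,4,5-tris(methoxymethoxy)phenyl]-2,6,10-trimethyldodeca-6,10-dienoic acid | COCOc1cc(C/C=C(\C)CC/C=C(\C)CCC[C@H](C)C(=O)O)c(OCOC)c(C=O)c1OCOC
F7 | step 17 | (2S,6E,10E)-12-[5-formyl-4-(methoxymethoxy)-3,6-dioxocyclohexa-1,4-dien-1-yl]-2,6,10-trimethyldodeca-6,10-dienoic acid | O=C1C(C=O)=C(OCOC)C(=O)C=C1C/C=C(\C)CC/C=C(\C)CCC[C@H](C)C(=O)O
F8 | step 17 | (2S,6E,10E)-12-(5-formyl-4-hydroxy-3,6-dioxocyclohexa-1,4-dien-1-yl)-2,6,10-trimethyldodeca-6,10-dienoic acid | O=C1C(C=O)=C(O)C(=O)C=C1C/C=C(\C)CC/C=C(\C)CCC[C@H](C)C(=O)O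
F9 | step 13 | pentacarbonyl[methoxy(1-(methoxymethoxy)vinyl)carbene]chromium | COC(=[Cr](=C=O)(=C=O)(=C=O)(=C=O)=C=O)C(=C)OCOC
F10 | step 13 | methyl (2S,6E,10E)-12-[2-hydroxy-5-methoxy-4-(methoxymethoxy)phenyl]-2,6,10-trimethyldodeca-6,10-dienoate | COc1cc(C/C=C(\C)CC/C=C(\C)CCC[C@H](C)C(=O)OC)c(O)cc1OCOC
F11 | step 13 | methyl (2S,6E,10E)-12-[3-formyl-2-hydroxy-5-methoxy-4-(methoxymethoxy)phenyl]-2,6,10-trimethyldodeca-6,10-dienoate | COc1cc(C/C=C(\C)CC/C=C(\C)CCC[C@H](C)C(=O)OC)c(O)c(C=O)c1OCOC
F12 | step 13 | (2S,6E,10E)-12-[3-formyl-2-hydroxy-5-methoxy-4-(methoxymethoxy)phenyl]-2,6,10-trimethyldodeca-6,10-dienoic acid | COc1cc(C/C=C(\C)CC/C=C(\C)CCC[C@H](C)C(=O)O)c(O)c(C=O)c1OCOC
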